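**Plan**
1. Cuts: O1–C8a (aryl ether), C3–C4 (enolate benzylation), C1'–C3 (aryl–CH2), O–prenyl and C1'–I; ring B itself at C3'–C4', C1'–C2' and C4'–C5'.
2. Enabling feature: ring B has oxygens at C2' and C4' flanking H–C3', the quaternary carbon on C5' beside the C4' oxygen, and C1' para to that oxygen. A vinylketene (C4', C1', C6', C5') and a silyloxyacetylene (C3', C2') give this pattern with the two oxygens already differentiated.
3. Forward: ring B by benzannulation (steps 1–5); iodide, prenyl ether and acetic acid chain (6–10); union with the ring A benzylic bromide (11–13); pyran ring closed last (14–15); desilylation (16).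
4. Stereochemistry: C3 (R) is set in step 13 by (R)-4-benzyloxazolidin-2-one and is not touched afterwards.

Key step: step 5

Remark: Ar = 5-(2-methylbut-3-en-2-yl)-4-[(3-methylbut-2-en-1-yl)oxy]-2-(triisopropylsilyloxy)phenyl (ring B with its C2' oxygen silylated); compounds 1, 3, 8, 17, 19, 22 and 25 are taken as purchased.

**Step 1**
Reactants: 1 2,2-dimethylbut-3-enoic acid
Product: 2 2,2-dimethylbut-3-en-1-ol
Conditions: LiAlH4, Et2O, 0 °C → rt; H2O/NaOH work-up
Reagents that add atoms: none
Why: Hydride reduction of the carboxylic acid with LiAlH4 gives the neopentyl alcohol and leaves the isolated terminal alkene untouched.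

**Step 2**
Reactants: 2 2,2-dimethylbut-3-en-1-ol, 3 dimethyl (2-oxopropyl)phosphonate
Product: 5 (E)-5,5-dimethylhepta-3,6-dien-2-one, via 2,2-dimethylbut-3-enal 4 (not isolated)
Conditions: Dess–Martin periodinane, CH2Cl2, 0 °C → rt; washed solution of 4 added to 3, LiCl, i-Pr2NEt, MeCN, rt
Reagents that add atoms: none
Why: Dess–Martin oxidation gives the volatile, non-enolisable aldehyde 4, which is used in solution in a Horner–Wadsworth–Emmons olefination under Masamune–Roush conditions, where the stabilised keto phosphonate anion gives the E enone.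

**Step 3**
Reactants: 5 (E)-5,5-dimethylhepta-3,6-dien-2-one
Product: 7 (E)-1-diazo-5,5-dimethylhepta-3,6-dien-2-one, via trifluoroacetyl diketone 6 (not isolated)
Conditions: LiN(SiMe3)2, THF, −78 °C; CF3CO2CH2CF3, −78 °C; dilute HCl wash; then MeSO2N3, Et3N, H2O (1 equiv), MeCN, rt
Reagents that add atoms: methanesulfonyl azide, CS(=O)(=O)N=[N+]=[N-]; 2,2,2-trifluoroethyl trifluoroacetate, O=C(OCC(F)(F)F)C(F)(F)F (its trifluoroacetyl group stays only in 6)
Why: Detrifluoroacetylative diazo transfer, in which the kinetic lithium enolate of the methyl ketone (no γ-hydrogen competes) is trifluoroacetylated and the activated diketone 6 takes the diazo group from the sulfonyl azide with loss of the trifluoroacetyl group, so that no diazomethane meets a conjugated alkene.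

**Step 4**
Reactants: 8 ethyl dibromoacetate
Product: 10 (triisopropylsilyloxy)ethyne, via lithium ethynolate 9 (not isolated)
Conditions: t-BuLi (4 equiv), THF, −78 → 0 °C; then i-Pr3SiCl, −78 °C → rt; aqueous work-up
Reagents that add atoms: triisopropylsilyl chloride, CC(C)[Si](Cl)(C(C)C)C(C)C
Why: Twofold bromine–lithium exchange gives an ester dianion that expels lithium ethoxide to form the lithium ynolate (ynolate formation from an α,α-dibromo ester), and the bulky silyl chloride traps it on oxygen as the isolable silyl ynol ether.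

**Step 5**
Reactants: 7 (E)-1-diazo-5,5-dimethylhepta-3,6-dien-2-one, 10 (triisopropylsilyloxy)ethyne
Product: 15 2-(2-methylbut-3-en-2-yl)-5-(triisopropylsilyloxy)phenol, via vinylketene 11 (not isolated), via cyclobutenone 12 (not isolated), via dienylketene 13 (not isolated), via cyclohexadienone 14 (not isolated)
Conditions: hν (medium-pressure Hg lamp, Pyrex filter, λ > 300 nm), 10 (1.5 equiv), ClCH2CH2Cl, 20 °C; then 80 °C in the dark
Reagents that add atoms: none
Why: Light above 300 nm expels N2 from 7 and the keto carbene rearranges (Wolff) to vinylketene 11, whose carbonyl carbon is attacked by the nucleophilic unsubstituted carbon of the ynol ether, so that a regioselective (2+2) cycloaddition gives the 4-alkenyl-3-silyloxycyclobutenone 12 (C3'–C4' and C1'–C2' bonds). Four-electron electrocyclic opening of 12 (by light or at 80 °C) gives dienylketene 13, which closes ring B by a thermal disrotatory six-electron electrocyclisation between the ketene carbon and the alkene carbon bearing the 1,1-dimethylallyl group (C4'–C5' bond), and dienone 14 tautomerises to the phenol. The closest known reaction is the second-generation Danheiser benzannulation (photochemical Wolff entry to the vinylketene) with trialkylsilyloxyalkynes, which gives resorcinol monosilyl ethers. No stereocentre survives, because the sp3 carbons of 12 and 14 are lost on ring opening and aromatisation. The selectivity needed is regiochemical and is secured by the polarisation of the ynol ether, which places the silyl ether at C2', the free hydroxyl at C4' beside the quaternary carbon and leaves C1' as CH para to that hydroxyl; the Pyrex cut-off keeps the isolated 3,3-dimethyl-1,4-diene out of di-π-methane chemistry and the E alkene holds the terminal vinyl group away from the ketene.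

**Step 6**
Reactants: 15 2-(2-methylbut-3-en-2-yl)-5-(triisopropylsilyloxy)phenol
Product: 16 4-iodo-2-(2-methylbut-3-en-2-yl)-5-(triisopropylsilyloxy)phenol
Conditions: N-iodosuccinimide (1.0 equiv), CH2Cl2, −40 → 0 °C, dark
Reagents that add atoms: N-iodosuccinimide, O=C1CCC(=O)N1I
Why: Electrophilic aromatic iodination, in which the position para to the free hydroxyl is the most activated open site, the carbon between the two oxygens is shielded by the silyl group and the monosubstituted neopentyl alkene is far less nucleophilic than the resorcinol-type ring at low temperature.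

**Step 7**
Reactants: 16 4-iodo-2-(2-methylbut-3-en-2-yl)-5-(triisopropylsilyloxy)phenol, 17 prenyl bromide (1-bromo-3-methylbut-2-ene)
Product: 18 {2-iodo-4-(2-methylbut-3-en-2-yl)-5-[(3-methylbut-2-en-1-yl)oxy]phenoxy}triisopropylsilane (Ar–I)
Conditions: 17 (1.3 equiv), K2CO3, DMF, rt
Reagents that add atoms: none
Why: Williamson ether synthesis, in which the phenoxide is alkylated on oxygen by the primary allylic bromide in a dipolar aprotic solvent while the aryl silyl ether tolerates anhydrous carbonate.

**Step 8**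
Reactants: 18 Ar–I, 19 ethyl bromoacetate
Product: 20 ethyl 2-Ar-acetate
Conditions: Zn dust (Me3SiCl-activated), 19, THF, rt to give BrZnCH2CO2Et; then 18, Pd2(dba)3 (2.5 mol %), XPhos (10 mol %), THF, 50 °C
Reagents that add atoms: none
Why: Negishi-type arylation of a Reformatsky reagent, in which oxidative addition of the aryl iodide to zerovalent palladium, transmetalation with the zinc ester enolate and reductive elimination form the C1'–C3 bond, the meta relation of iodide and allyl group ruling out an intramolecular Heck reaction.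

**Step 9**
Reactants: 20 ethyl 2-Ar-acetate
Product: 21 2-Ar-acetic acid
Conditions: LiOH·H2O (3 equiv), THF/H2O 3:1, 0 °C → rt; then cold 1 M HCl to pH 3–4
Reagents that add atoms: lithium hydroxide, [Li+].[OH-]
Why: Saponification of the unhindered ethyl ester at low temperature, under which the hindered aryl triisopropylsilyl ether and the prenyl ether should persist.

**Step 10**
Reactants: 21 2-Ar-acetic acid, 22 (R)-4-benzyloxazolidin-2-one
Product: 24 (R)-4-benzyl-3-(2-Ar-acetyl)oxazolidin-2-one, via mixed pivalic anhydride 23 (not isolated)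
Conditions: t-BuCOCl, Et3N, THF, −20 °C; then 22, LiCl, −20 °C → rt
Reagents that add atoms: pivaloyl chloride, CC(C)(C)C(=O)Cl (its acyl group stays only in 23)
Why: N-Acylation of the oxazolidinone through the mixed pivalic anhydride with LiCl assistance, the tert-butyl group directing attack to the arylacetyl carbonyl.

**Step 11**
Reactants: 25 3-bromo-4-methylphenol
Product: 26 (3-bromo-4-methylphenoxy)triisopropylsilane
Conditions: i-Pr3SiCl, imidazole, DMF, rt
Reagents that add atoms: triisopropylsilyl chloride, CC(C)[Si](Cl)(C(C)C)C(C)C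
Why: Standard silyl ether formation from a phenol with the silyl chloride and imidazole.

**Step 12**
Reactants: 26 (3-bromo-4-methylphenoxy)triisopropylsilane
Product: 27 [3-bromo-4-(bromomethyl)phenoxy]triisopropylsilane
Conditions: N-bromosuccinimide (1.05 equiv), AIBN (5 mol %), PhCF3, 80 °C
Reagents that add atoms: N-bromosuccinimide, O=C1CCC(=O)N1Br
Why: Wohl–Ziegler bromination, in which the bromine-atom chain abstracts the benzylic hydrogen while the non-polar medium, the ring bromine and the bulky silyl ether disfavour ionic ring bromination.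

**Step 13**
Reactants: 24 (R)-4-benzyl-3-(2-Ar-acetyl)oxazolidin-2-one, 27 [3-bromo-4-(bromomethyl)phenoxy]triisopropylsilane
Product: 28 (R)-4-benzyl-3-{(2R)-2-Ar-3-[2-bromo-4-(triisopropylsilyloxy)phenyl]propanoyl}oxazolidin-2-one
Conditions: NaN(SiMe3)2 (1.1 equiv), THF, −78 °C; then 27 (1.3 equiv), −78 → −40 °C; saturated aqueous NH4Cl
Reagents that add atoms: none
Why: Evans asymmetric alkylation, in which the chelated Z sodium enolate is shielded on one face by the benzyl group of the (R)-auxiliary and the benzylic bromide attacks the other face, forming the C3–C4 bond and setting C3 as (R).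

**Step 14**
Reactants: 28 (R)-4-benzyl-3-{(2R)-2-Ar-3-[2-bromo-4-(triisopropylsilyloxy)phenyl]propanoyl}oxazolidin-2-one
Product: 29 (2R)-2-Ar-3-[2-bromo-4-(triisopropylsilyloxy)phenyl]propan-1-ol
Conditions: LiBH4 (2 equiv), H2O (2 equiv), Et2O/THF, 0 °C
Reagents that add atoms: none
Why: Reductive cleavage of the N-acyloxazolidinone with LiBH4, in which hydride attacks the exocyclic carbonyl and releases the primary alcohol and the auxiliary without touching the stereocentre, the aryl bromide, the alkenes or the silyl ethers.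

**Step 15**
Reactants: 29 (2R)-2-Ar-3-[2-bromo-4-(triisopropylsilyloxy)phenyl]propan-1-ol
Product: 30 triisopropyl{[(3R)-3-Ar-3,4-dihydro-2H-chromen-7-yl]oxy}silane
Conditions: Pd(OAc)2 (5 mol %), 2-(di-tert-butylphosphino)-1,1'-binaphthyl (6 mol %), Cs2CO3 (1.5 equiv), toluene, 65 °C
Reagents that add atoms: none
Why: Intramolecular Buchwald–Hartwig etherification, in which oxidative addition of the aryl bromide to zerovalent palladium, alkoxide coordination and C–O reductive elimination promoted by the bulky phosphine close the six-membered pyran ring (O1–C8a) without involving C3.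

**Step 16**
Reactants: 30 triisopropyl{[(3R)-3-Ar-3,4-dihydro-2H-chromen-7-yl]oxy}silane
Product: 31 manuifolin D, (3R)-3-{2-hydroxy-5-(2-methylbut-3-en-2-yl)-4-[(3-methylbut-2-en-1-yl)oxy]phenyl}-3,4-dihydro-2H-chromen-7-ol
Conditions: Bu4NF (2.5 equiv), AcOH (2.5 equiv), THF, 0 °C → rt
Reagents that add atoms: none
Why: Fluoride-induced cleavage of both aryl silyl ethers (desilylation), buffered with acetic acid so that the phenoxides are protonated as they form, leaves the prenyl ether, the 1,1-dimethylallyl group and C3 untouched.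

**Compound list**
1 | 2,2-dimethylbut-3-enoic acid | C=CC(C)(C)C(=O)O | starting material
2 | 2,2-dimethylbut-3-en-1-ol | C=CC(C)(C)CO | intermediate
3 | dimethyl (2-oxopropyl)phosphonate | COP(=O)(CC(C)=O)OC | starting material
4 | 2,2-dimethylbut-3-enal | C=CC(C)(C)C=O | intermediate
5 | (E)-5,5-dimethylhepta-3,6-dien-2-one | CC(=O)/C=C/C(C)(C)C=C | intermediate
6 | (E)-1,1,1-trifluoro-7,7-dimethylnona-5,8-diene-2,4-dione | O=C(CC(=O)/C=C/C(C)(C)C=C)C(F)(F)F | intermediate
7 | (E)-1-diazo-5,5-dimethylhepta-3,6-dien-2-one | [N-]=[N+]=CC(=O)/C=C/C(C)(C)C=C | intermediate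
8 | ethyl dibromoacetate | CCOC(=O)C(Br)Br | starting material
9 | lithium ethynolate | [Li+].[O-]C#C | intermediate
10 | (triisopropylsilyloxy)ethyne | C#CO[Si](C(C)C)(C(C)C)C(C)C | intermediate
11 | (E)-5,5-dimethylhepta-1,3,6-trien-1-one (vinylketene) | O=C=C/C=C/C(C)(C)C=C | intermediate
12 | 4-[(E)-3,3-dimethylpenta-1,4-dienyl]-3-(triisopropylsilyloxy)cyclobut-2-en-1-one | O=C1C=C(O[Si](C(C)C)(C(C)C)C(C)C)C1/C=C/C(C)(C)C=C | intermediate
13 | (3E,5E)-7,7-dimethyl-3-(triisopropylsilyloxy)nona-1,3,5,8-tetraen-1-one (dienylketene) | O=C=C/C(O[Si](C(C)C)(C(C)C)C(C)C)=C\C=C\C(C)(C)C=C | intermediate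
14 | 6-(2-methylbut-3-en-2-yl)-3-(triisopropylsilyloxy)cyclohexa-2,4-dien-1-one | O=C1C=C(O[Si](C(C)C)(C(C)C)C(C)C)C=CC1C(C)(C)C=C | intermediate
15 | 2-(2-methylbut-3-en-2-yl)-5-(triisopropylsilyloxy)phenol | C=CC(C)(C)c1ccc(O[Si](C(C)C)(C(C)C)C(C)C)cc1O | intermediate
16 | 4-iodo-2-(2-methylbut-3-en-2-yl)-5-(triisopropylsilyloxy)phenol | C=CC(C)(C)c1cc(I)c(O[Si](C(C)C)(C(C)C)C(C)C)cc1O | intermediate
17 | prenyl bromide (1-bromo-3-methylbut-2-ene) | CC(C)=CCBr | starting material
18 | {2-iodo-4-(2-methylbut-3-en-2-yl)-5-[(3-methylbut-2-en-1-yl)oxy]phenoxy}triisopropylsilane | C=CC(C)(C)c1cc(I)c(O[Si](C(C)C)(C(C)C)C(C)C)cc1OCC=C(C)C | intermediate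
19 | ethyl bromoacetate | CCOC(=O)CBr | starting material
20 | ethyl 2-Ar-acetate | CCOC(=O)Cc1cc(C(C)(C)C=C)c(OCC=C(C)C)cc1O[Si](C(C)C)(C(C)C)C(C)C | intermediate
21 | 2-Ar-acetic acid | OC(=O)Cc1cc(C(C)(C)C=C)c(OCC=C(C)C)cc1O[Si](C(C)C)(C(C)C)C(C)C | intermediate
22 | (R)-4-benzyloxazolidin-2-one | O=C1N[C@H](Cc2ccccc2)CO1 | starting material
23 | 2-Ar-acetic pivalic anhydride | CC(C)(C)C(=O)OC(=O)Cc1cc(C(C)(C)C=C)c(OCC=C(C)C)cc1O[Si](C(C)C)(C(C)C)C(C)C | intermediate
24 | (R)-4-benzyl-3-(2-Ar-acetyl)oxazolidin-2-one | C=CC(C)(C)c1cc(CC(=O)N2[C@H](Cc3ccccc3)COC2=O)c(O[Si](C(C)C)(C(C)C)C(C)C)cc1OCC=C(C)C | intermediate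
25 | 3-bromo-4-methylphenol | Cc1ccc(O)cc1Br | starting material
26 | (3-bromo-4-methylphenoxy)triisopropylsilane | Cc1ccc(O[Si](C(C)C)(C(C)C)C(C)C)cc1Br | intermediate
27 | [3-bromo-4-(bromomethyl)phenoxy]triisopropylsilane | BrCc1ccc(O[Si](C(C)C)(C(C)C)C(C)C)cc1Br | intermediate
28 | (R)-4-benzyl-3-{(2R)-2-Ar-3-[2-bromo-4-(triisopropylsilyloxy)phenyl]propanoyl}oxazolidin-2-one | C=CC(C)(C)c1cc([C@@H](Cc2ccc(O[Si](C(C)C)(C(C)C)C(C)C)cc2Br)C(=O)N2[C@H](Cc3ccccc3)COC2=O)c(O[Si](C(C)C)(C(C)C)C(C)C)cc1OCC=C(C)C | intermediate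
29 | (2R)-2-Ar-3-[2-bromo-4-(triisopropylsilyloxy)phenyl]propan-1-ol | C=CC(C)(C)c1cc([C@@H](Cc2ccc(O[Si](C(C)C)(C(C)C)C(C)C)cc2Br)CO)c(O[Si](C(C)C)(C(C)C)C(C)C)cc1OCC=C(C)C | intermediate
30 | triisopropyl{[(3R)-3-Ar-3,4-dihydro-2H-chromen-7-yl]oxy}silane | C=CC(C)(C)c1cc([C@@H]2COc3cc(O[Si](C(C)C)(C(C)C)C(C)C)ccc3C2)c(O[Si](C(C)C)(C(C)C)C(C)C)cc1OCC=C(C)C | intermediate
31 | manuifolin D | C=CC(C)(C)c1cc([C@@H]2COc3cc(O)ccc3C2)c(O)cc1OCC=C(C)C | target

**Count**
Total steps: 16. Longest linear sequence: 13 steps (1, 2, 3, 5, 6, 7, 8, 9, 10, 13, 14, 15, 16).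

**Steps most likely to fail**

Step 5. What may go wrong: light absorbed by the dienone or by the product could divert material into di-π-methane-type rearrangement of the 1,4-diene or E/Z isomerisation before nitrogen loss, or the cyclobutenone could stall. The fallback sets out from 7 and comes back at 15; it makes the same vinylketene in the dark. AgO2CPh (silver benzoate) and Et3N in aqueous THF should convert 7 by Arndt–Eistert-type Wolff rearrangement and water capture into (E)-5,5-dimethylhepta-3,6-dienoic acid F1. Oxalyl chloride with a trace of DMF in CH2Cl2 should give (E)-5,5-dimethylhepta-3,6-dienoyl chloride F2. Slow addition of F2 to Et3N and 10 in toluene at 80 °C should release vinylketene 11 by dehydrochlorination, and 11 then passes through 12, 13 and 14 to phenol 15.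

Step 6. What may go wrong: iodonium transfer to the terminal alkene with capture by the neighbouring hydroxyl (iodoetherification to a dihydrobenzofuran), or iodination between the two oxygens. The fallback sets out from 15 and comes back at 18; it reverses the order so that no free hydroxyl is present during iodination. Alkylation of 15 with 17 and K2CO3 in DMF should give triisopropyl{4-(2-methylbut-3-en-2-yl)-3-[(3-methylbut-2-en-1-yl)oxy]phenoxy}silane F3. N-Iodosuccinimide in MeCN at 0 °C should then iodinate F3 para to the prenyloxy group, the only unhindered activated site, to give 18.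

Step 15. What may go wrong: β-hydride elimination from the alkoxypalladium intermediate (aldehyde and debrominated arene), or base-induced silyl transfer from the ring B oxygen to the primary alkoxide. The fallback sets out from 29 and comes back at 30; it turns the C–Br bond into C–OH and closes the ring at the alkyl carbon instead. Miyaura borylation (B2pin2, PdCl2(dppf), KOAc, dioxane, 80 °C) should give (2R)-2-Ar-3-[2-(4,4,5,5-tetramethyl-1,3,2-dioxaborolan-2-yl)-4-(triisopropylsilyloxy)phenyl]propan-1-ol F4. Oxidation with NaBO3·4H2O in THF/H2O should give 2-[(2R)-2-Ar-3-hydroxypropyl]-5-(triisopropylsilyloxy)phenol F5. Mitsunobu closure (PPh3, DIAD, THF, 0 °C) should give 30, since only the ring A phenol is free while the ring B oxygen is still silylated.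

**Further compounds**
F1 | step 5 | (E)-5,5-dimethylhepta-3,6-dienoic acid | OC(=O)C/C=C/C(C)(C)C=C
F2 | step 5 | (E)-5,5-dimethylhepta-3,6-dienoyl chloride | ClC(=O)C/C=C/C(C)(C)C=C
F3 | step 6 | triisopropyl{4-(2-methylbut-3-en-2-yl)-3-[(3-methylbut-2-en-1-yl)oxy]phenoxy}silane | C=CC(C)(C)c1ccc(O[Si](C(C)C)(C(C)C)C(C)C)cc1OCC=C(C)C
F4 | step 15 | (2R)-2-Ar-3-[2-(4,4,5,5-tetramethyl-1,3,2-dioxaborolan-2-yl)-4-(triisopropylsilyloxy)phenyl]propan-1-ol | C=CC(C)(C)c1cc([C@@H](Cc2ccc(O[Si](C(C)C)(C(C)C)C(C)C)cc2B3OC(C)(C)C(C)(C)O3)CO)c(O[Si](C(C)C)(C(C)C)C(C)C)cc1OCC=C(C)C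
F5 | step 15 | 2-[(2R)-2-Ar-3-hydroxypropyl]-5-(triisopropylsilyloxy)phenol | C=CC(C)(C)c1cc([C@@H](Cc2ccc(O[Si](C(C)C)(C(C)C)C(C)C)cc2O)CO)c(O[Si](C(C)C)(C(C)C)C(C)C)cc1OCC=C(C)C
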